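The quinone ring (C1 carbonyl, C2 hydroxyl, C3 prenylated indolyl, C4 carbonyl, C5 prenyl, C6 indolyl) is disconnected at C1–C2 and C5–C6. A Danheiser benzannulation makes both bonds in one operation: a 4-indolyl-2-prenyl-3-siloxycyclobutenone delivers C2–C3–C4–C5 through its vinylketene, and 3-ethynylindole delivers C1 and C6. The step exploits the meta relation of the oxygens on C2 and C4 (cyclobutenone carbonyl and siloxy group) and the donor-polarised alkyne, whose terminal carbon, the future C1, ends up beside C2. C1 arrives bearing hydrogen, para to the C4 oxygen, so desilylation and Teuber oxidation complete the hydroxyquinone.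

Key step: step 6

Assumption: the target has no stereocentre, the single stereocentre made on the way (the cyclobutenone CH) is carried as a racemate and erased in the key step, and 3-ethynyl-1H-indole, ethyl 4-methylpent-3-enoate and prenylmagnesium chloride (THF solution) are taken as catalogue compounds.

Step 1
Reactants: 1 succinic anhydride; 2 (3-methylbut-2-en-1-yl)magnesium chloride (prenylmagnesium chloride)
Product: 3 5,5-dimethyl-4-oxohept-6-enoic acid
Conditions: 2 added to 1 (1.3 equiv), THF, −78 °C; then 1 M HCl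
Reagents that add atoms: none
Why: Acylation of an allylic Grignard reagent by a cyclic anhydride, in which the prenyl reagent reacts through its tertiary γ-carbon (six-membered transition state) to give the α,α-dimethylallyl ketone, while inverse addition at −78 °C and the hindered, carboxylate-bearing ketone should suppress a second addition.

Step 2
Reactants: 3 5,5-dimethyl-4-oxohept-6-enoic acid; 4 phenylhydrazine
Product: 6 2-[2-(2-methylbut-3-en-2-yl)-1H-indol-3-yl]acetic acid, via phenylhydrazone 5 (not isolated)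
Conditions: AcOH, rt; then ZnCl2, AcOH, 80 °C
Reagents that add atoms: none
Why: Fischer indole synthesis, in which the ene-hydrazine can form only toward the methylene side because the other α-carbon is quaternary, so the [3,3] shift and loss of ammonia should place the 2-methylbut-3-en-2-yl group on C2 and the acetic acid arm on C3, as in the classical levulinic acid case.

Step 3
Reactants: 7 ethyl 4-methylpent-3-enoate
Product: 10 triisopropyl[(5-methylhex-4-en-1-yn-1-yl)oxy]silane, via lithium dibromoenolate 8 (not isolated), via lithium ynolate 9 (not isolated)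
Conditions: CH2Br2, lithium 2,2,6,6-tetramethylpiperidide (LiTMP), THF, −78 °C; LiN(SiMe3)2, −78 °C; n-BuLi, −78 to 0 °C; i-Pr3SiCl, −78 to 0 °C
Reagents that add atoms: dibromomethane, BrCBr; chlorotri(propan-2-yl)silane, CC(C)[Si](Cl)(C(C)C)C(C)C
Why: Kowalski ester homologation stopped at the ynolate stage, in which dibromomethyllithium adds to the ester, bromine–lithium exchange on enolate 8 triggers a carbenoid 1,2-shift to ynolate 9, and the bulky silyl chloride should silylate on oxygen.

Step 4
Reactants: 6 2-[2-(2-methylbut-3-en-2-yl)-1H-indol-3-yl]acetic acid; 10 triisopropyl[(5-methylhex-4-en-1-yn-1-yl)oxy]silane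
Product: 13 4-[2-(2-methylbut-3-en-2-yl)-1H-indol-3-yl]-2-(3-methylbut-2-en-1-yl)-3-[(triisopropylsilyl)oxy]cyclobut-2-en-1-one (racemic), via acid chloride 11 (not isolated), via indolylketene 12 (not isolated)
Conditions: 1-chloro-N,N,2-trimethylprop-1-en-1-amine, CH2Cl2, 0 °C; then 10 (1.5 equiv), Et3N (slow addition), CH2Cl2, 0 °C to rt
Reagents that add atoms: none
Why: Ketene–siloxyalkyne [2+2] cycloaddition, in which the alkyl-bearing alkyne carbon (β to oxygen, nucleophilic) should bond to the ketene carbonyl carbon to give the 3-siloxy-2-prenylcyclobutenone, the indole N–H being shielded by the adjacent quaternary carbon and the new C4 stereocentre forming as a racemate that step 6 erases.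

Step 5
Reactants: 14 3-ethynyl-1H-indole
Product: 15 3-ethynyl-1-(triisopropylsilyl)-1H-indole
Conditions: NaH, THF, 0 °C; i-Pr3SiCl, 0 °C to rt
Reagents that add atoms: chlorotri(propan-2-yl)silane, CC(C)[Si](Cl)(C(C)C)C(C)C
Why: N-silylation of the indolide anion, which NaH should form selectively because the N–H is several pK units more acidic than the alkyne C–H.

Step 6
Reactants: 13 the cyclobutenone; 15 3-ethynyl-1-(triisopropylsilyl)-1H-indole
Product: 20 2-[2-(2-methylbut-3-en-2-yl)-1H-indol-3-yl]-4-(3-methylbut-2-en-1-yl)-3-[(triisopropylsilyl)oxy]-5-[1-(triisopropylsilyl)-1H-indol-3-yl]phenol, via vinylketene 16 (not isolated), via 2-vinylcyclobutenone 17 (not isolated), via dienylketene 18 (not isolated), via cyclohexa-2,4-dienone 19 (not isolated)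
Conditions: 15 (1.5 equiv), toluene (0.5 M), 110 °C, sealed tube
Reagents that add atoms: none
Why: Danheiser benzannulation (cyclobutenone plus alkyne): conrotatory 4π opening of 13 gives vinylketene 16, whose ketene C=C adds the alkyne in a [2+2] cycloaddition to give 17, a second 4π opening gives dienylketene 18, and a disrotatory 6π electrocyclisation followed by enolisation of 19 gives the phenol. The two new ring bonds, C1–C6 and C4–C5 of the phenol (later C2–C1 and C5–C6 of the quinone), arise together in the [2+2] event; the transient four-membered ring closes by that cycloaddition and the six-membered ring by the 6π electrocyclisation. No stereocentre survives, because C4 of 13 and the quaternary carbon of 17 both become sp2 ring carbons. The selectivity needed is the orientation of the [2+2] step: the terminal alkyne carbon is the unhindered, nucleophilic end (the indole nitrogen of 15 pushes through C2=C3 and stabilises positive charge on the internal carbon), so it should bond to the electrophilic ketene carbonyl carbon while the indolyl-bearing carbon bonds to the prenyl-bearing α-carbon. The quaternary 2-methylbut-3-en-2-yl group on C2 of the first indole blocks a competing 6π closure of 16 onto that indole, and N-silylation keeps the N–H of the second indole from adding to the ketenes.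

Step 7
Reactants: 20 the bis-silylated phenol
Product: 21 5-(1H-indol-3-yl)-2-[2-(2-methylbut-3-en-2-yl)-1H-indol-3-yl]-4-(3-methylbut-2-en-1-yl)benzene-1,3-diol
Conditions: Bu4NF (2.5 equiv), THF, 0 °C to rt, argon; then aq. NH4Cl
Reagents that add atoms: none
Why: Fluoride-induced desilylation, which should cleave the aryl Si–O and the indole Si–N bonds alike and leave the alkenes untouched.

Step 8
Reactants: 21 the resorcinol
Product: 22 2-hydroxy-6-(1H-indol-3-yl)-3-[2-(2-methylbut-3-en-2-yl)-1H-indol-3-yl]-5-(3-methylbut-2-en-1-yl)cyclohexa-2,5-diene-1,4-dione (CNP0134649.0)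
Conditions: (KSO3)2NO (2.2 equiv), aq. KH2PO4, acetone/H2O, 0 °C to rt
Reagents that add atoms: potassium nitrosodisulfonate (Fremy's salt), [O]N(S(=O)(=O)[O-])S(=O)(=O)[O-].[K+].[K+]
Why: Teuber oxidation of a phenol by the nitroxyl radical salt, in which the only unsubstituted ring carbon (C6, para to the C3 hydroxyl and ortho to the C1 hydroxyl) should take up the oxygen to give the 2-hydroxy-1,4-benzoquinone, with indole N–H groups and isolated alkenes inert to this oxidant.

Compound list
1 | succinic anhydride | O=C1CCC(=O)O1 | starting material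
2 | (3-methylbut-2-en-1-yl)magnesium chloride | CC(C)=CC[Mg]Cl | starting material
3 | 5,5-dimethyl-4-oxohept-6-enoic acid | C=CC(C)(C)C(=O)CCC(=O)O | intermediate
4 | phenylhydrazine | NNc1ccccc1 | starting material
5 | (E)-5,5-dimethyl-4-(2-phenylhydrazinylidene)hept-6-enoic acid | C=CC(C)(C)/C(CCC(=O)O)=N/Nc1ccccc1 | intermediate (not isolated)
6 | 2-[2-(2-methylbut-3-en-2-yl)-1H-indol-3-yl]acetic acid | C=CC(C)(C)c1[nH]c2ccccc2c1CC(=O)O | intermediate
7 | ethyl 4-methylpent-3-enoate | CCOC(=O)CC=C(C)C | starting material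
8 | lithium 1,1-dibromo-5-methylhexa-1,4-dien-2-olate | CC(C)=CCC([O-])=C(Br)Br.[Li+] | intermediate (not isolated)
9 | lithium 5-methylhex-4-en-1-yn-1-olate | CC(C)=CCC#C[O-].[Li+] | intermediate (not isolated)
10 | triisopropyl[(5-methylhex-4-en-1-yn-1-yl)oxy]silane | CC(C)=CCC#CO[Si](C(C)C)(C(C)C)C(C)C | intermediate
11 | 2-[2-(2-methylbut-3-en-2-yl)-1H-indol-3-yl]acetyl chloride | C=CC(C)(C)c1[nH]c2ccccc2c1CC(=O)Cl | intermediate (not isolated)
12 | 2-[2-(2-methylbut-3-en-2-yl)-1H-indol-3-yl]ethen-1-one (ketene) | C=CC(C)(C)c1[nH]c2ccccc2c1C=C=O | intermediate (not isolated)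
13 | 4-[2-(2-methylbut-3-en-2-yl)-1H-indol-3-yl]-2-(3-methylbut-2-en-1-yl)-3-[(triisopropylsilyl)oxy]cyclobut-2-en-1-one, racemic | O=C1C(CC=C(C)C)=C(O[Si](C(C)C)(C(C)C)C(C)C)C1c1c(C(C)(C)C=C)[nH]c2ccccc12 | intermediate
14 | 3-ethynyl-1H-indole | C#Cc1c[nH]c2ccccc12 | starting material
15 | 3-ethynyl-1-(triisopropylsilyl)-1H-indole | C#Cc1cn([Si](C(C)C)(C(C)C)C(C)C)c2ccccc12 | intermediate
16 | vinylketene from ring opening of 13 (indolyl group trans to the ketene-bearing carbon) | O=C=C(CC=C(C)C)/C(O[Si](C(C)C)(C(C)C)C(C)C)=C/c1c(C(C)(C)C=C)[nH]c2ccccc12 | intermediate (not isolated)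
17 | 2-vinylcyclobutenone from [2+2] addition of 15 to 16, racemic | O=C1C=C(c2cn([Si](C(C)C)(C(C)C)C(C)C)c3ccccc23)C1(CC=C(C)C)/C(O[Si](C(C)C)(C(C)C)C(C)C)=C/c1c(C(C)(C)C=C)[nH]c2ccccc12 | intermediate (not isolated)
18 | dienylketene from ring opening of 17 (ketene arm and siloxyvinyl arm cis) | O=C=C/C(c1cn([Si](C(C)C)(C(C)C)C(C)C)c2ccccc12)=C(CC=C(C)C)\C(O[Si](C(C)C)(C(C)C)C(C)C)=C\c1c(C(C)(C)C=C)[nH]c2ccccc12 | intermediate (not isolated)
19 | cyclohexa-2,4-dienone from 6π closure of 18, racemic | O=C1C=C(c2cn([Si](C(C)C)(C(C)C)C(C)C)c3ccccc23)C(CC=C(C)C)=C(O[Si](C(C)C)(C(C)C)C(C)C)C1c1c(C(C)(C)C=C)[nH]c2ccccc12 | intermediate (not isolated)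
20 | 2-[2-(2-methylbut-3-en-2-yl)-1H-indol-3-yl]-4-(3-methylbut-2-en-1-yl)-3-[(triisopropylsilyl)oxy]-5-[1-(triisopropylsilyl)-1H-indol-3-yl]phenol | Oc1cc(-c2cn([Si](C(C)C)(C(C)C)C(C)C)c3ccccc23)c(CC=C(C)C)c(O[Si](C(C)C)(C(C)C)C(C)C)c1-c1c(C(C)(C)C=C)[nH]c2ccccc12 | intermediate
21 | 5-(1H-indol-3-yl)-2-[2-(2-methylbut-3-en-2-yl)-1H-indol-3-yl]-4-(3-methylbut-2-en-1-yl)benzene-1,3-diol | Oc1cc(-c2c[nH]c3ccccc23)c(CC=C(C)C)c(O)c1-c1c(C(C)(C)C=C)[nH]c2ccccc12 | intermediate
22 | 2-hydroxy-6-(1H-indol-3-yl)-3-[2-(2-methylbut-3-en-2-yl)-1H-indol-3-yl]-5-(3-methylbut-2-en-1-yl)cyclohexa-2,5-diene-1,4-dione | C=CC(C)(C)c1[nH]c2ccccc2c1C1=C(O)C(=O)C(c2c[nH]c3ccccc23)=C(CC=C(C)C)C1=O | target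

Total step count: 8. Longest linear sequence: 6 steps (steps 1, 2, 4, 6, 7, 8).

Steps most likely to fail

Step 6. The [2+2] capture of vinylketene 16 by the aryl alkyne may be slower than self-condensation of the ketene or its O-acylation of phenol already formed, so that little of the cascade reaches the arene. The fallback sets out from 13 and comes back at 20. Cyclobutenone 13 would be heated in toluene at 80 °C with ethynyl methyl sulfide, a sulfur-activated ketenophile of the classical kind. Its terminal carbon again bonds to the ketene carbonyl carbon, so the same two ring bonds form in the same cascade and give 2-[2-(2-methylbut-3-en-2-yl)-1H-indol-3-yl]-4-(3-methylbut-2-en-1-yl)-5-(methylsulfanyl)-3-[(triisopropylsilyl)oxy]phenol F1. A nickel-catalysed Kumada coupling of the aryl methyl sulfide (NiCl2(dppp), THF/toluene, 70 °C) with [1-(triisopropylsilyl)-1H-indol-3-yl]magnesium bromide F2 would then replace the methylsulfanyl group by the indolyl group and give 20. F2 would be made from commercial 3-bromo-1-(triisopropylsilyl)indole with t-BuLi at −78 °C and then MgBr2·OEt2, and used in excess to cover the O–H and N–H.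

Step 4. Acylation of the free indole nitrogen by acid chloride 11 or ketene 12, leading to oligomers, may outrun the cycloaddition with 10. The fallback sets out from 6 and comes back at 21, with the indole nitrogen masked throughout.
- Acid 6 would be treated with NaH (2.2 equiv) and 2-(trimethylsilyl)ethoxymethyl chloride (2.2 equiv) in DMF to give [2-(trimethylsilyl)ethoxy]methyl 2-[2-(2-methylbut-3-en-2-yl)-1-{[2-(trimethylsilyl)ethoxy]methyl}-1H-indol-3-yl]acetate F3.
- LiOH in THF/H2O would free the acid, 2-[2-(2-methylbut-3-en-2-yl)-1-{[2-(trimethylsilyl)ethoxy]methyl}-1H-indol-3-yl]acetic acid F4.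
- The procedure of step 4 with 10 would give the N-protected cyclobutenone 4-[2-(2-methylbut-3-en-2-yl)-1-{[2-(trimethylsilyl)ethoxy]methyl}-1H-indol-3-yl]-2-(3-methylbut-2-en-1-yl)-3-[(triisopropylsilyl)oxy]cyclobut-2-en-1-one F5.
- The procedure of step 6 with 15 would give the N-protected phenol 2-[2-(2-methylbut-3-en-2-yl)-1-{[2-(trimethylsilyl)ethoxy]methyl}-1H-indol-3-yl]-4-(3-methylbut-2-en-1-yl)-3-[(triisopropylsilyl)oxy]-5-[1-(triisopropylsilyl)-1H-indol-3-yl]phenol F6.
- Bu4NF (excess) with ethylenediamine in DMF at 80 °C would remove all three silicon-based groups and give 21.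

Step 2. Hot acid may trigger cationic rearrangement of the 1,1-dimethylallyl group, or the hydrazone acid may cyclise to an N-phenyl dihydropyridazinone instead of undergoing the [3,3] shift. The fallback sets out from 2 and comes back at 6, building the quaternary centre on a preformed indole under basic, cold conditions.
- Grignard reagent 2 and B-methoxy-9-borabicyclo[3.3.1]nonane (THF, 0 °C) would give 9-(3-methylbut-2-en-1-yl)-9-borabicyclo[3.3.1]nonane F7.
- Commercial methyl 2-(1H-indol-3-yl)acetate would be chlorinated with t-BuOCl and Et3N in THF at −78 °C to methyl 2-(3-chloro-3H-indol-3-yl)acetate F8 (not isolated).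
- F7 would add to F8 at C2 with allylic transposition, followed by loss of HCl, to give methyl 2-[2-(2-methylbut-3-en-2-yl)-1H-indol-3-yl]acetate F9.
- LiOH in THF/H2O would give 6.

Further compounds
F1 | step 6 | 2-[2-(2-methylbut-3-en-2-yl)-1H-indol-3-yl]-4-(3-methylbut-2-en-1-yl)-5-(methylsulfanyl)-3-[(triisopropylsilyl)oxy]phenol | Oc1cc(SC)c(CC=C(C)C)c(O[Si](C(C)C)(C(C)C)C(C)C)c1-c1c(C(C)(C)C=C)[nH]c2ccccc12
F2 | step 6 | [1-(triisopropylsilyl)-1H-indol-3-yl]magnesium bromide | Br[Mg]c1cn([Si](C(C)C)(C(C)C)C(C)C)c2ccccc12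
F3 | step 4 | [2-(trimethylsilyl)ethoxy]methyl 2-[2-(2-methylbut-3-en-2-yl)-1-{[2-(trimethylsilyl)ethoxy]methyl}-1H-indol-3-yl]acetate | C=CC(C)(C)c1n(COCC[Si](C)(C)C)c2ccccc2c1CC(=O)OCOCC[Si](C)(C)C
F4 | step 4 | 2-[2-(2-methylbut-3-en-2-yl)-1-{[2-(trimethylsilyl)ethoxy]methyl}-1H-indol-3-yl]acetic acid | C=CC(C)(C)c1n(COCC[Si](C)(C)C)c2ccccc2c1CC(=O)O
F5 | step 4 | 4-[2-(2-methylbut-3-en-2-yl)-1-{[2-(trimethylsilyl)ethoxy]methyl}-1H-indol-3-yl]-2-(3-methylbut-2-en-1-yl)-3-[(triisopropylsilyl)oxy]cyclobut-2-en-1-one, racemic | O=C1C(CC=C(C)C)=C(O[Si](C(C)C)(C(C)C)C(C)C)C1c1c(C(C)(C)C=C)n(COCC[Si](C)(C)C)c2ccccc12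
F6 | step 4 | 2-[2-(2-methylbut-3-en-2-yl)-1-{[2-(trimethylsilyl)ethoxy]methyl}-1H-indol-3-yl]-4-(3-methylbut-2-en-1-yl)-3-[(triisopropylsilyl)oxy]-5-[1-(triisopropylsilyl)-1H-indol-3-yl]phenol | Oc1cc(-c2cn([Si](C(C)C)(C(C)C)C(C)C)c3ccccc23)c(CC=C(C)C)c(O[Si](C(C)C)(C(C)C)C(C)C)c1-c1c(C(C)(C)C=C)n(COCC[Si](C)(C)C)c2ccccc12
F7 | step 2 | 9-(3-methylbut-2-en-1-yl)-9-borabicyclo[3.3.1]nonane | CC(C)=CCB1C2CCCC1CCC2
F8 | step 2 | methyl 2-(3-chloro-3H-indol-3-yl)acetate, racemic | COC(=O)CC1(Cl)C=Nc2ccccc12
F9 | step 2 | methyl 2-[2-(2-methylbut-3-en-2-yl)-1H-indol-3-yl]acetate | COC(=O)Cc1c(C(C)(C)C=C)[nH]c2ccccc12
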